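**Retrosynthetic overview**

1. The last bond is O(C3')–C4: the C9 naphthol, para to C4a, is oxidised to a para-quinone methide, and the catechol oxygen already held on the C3 ketal carbon closes the cis-fused dioxane, so C3 relays its configuration to C4.
2. Key disconnection, a (3+3) annulation of ring C that joins both halves: C3–C4 by enantioselective phase-transfer benzylation and C1–C10a by palladium-catalysed α-arylation in one flask. It is possible because the C2 ketone of ring C lies between two fully substituted carbons, the acidic ketal carbon C3 and the gem-dimethyl carbon C1, facing the ortho pair C4a(CH2)/C10a of ring B.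
3. Electrophile: a 2-bromo-1-(bromomethyl)naphthalene (rings A and B), ring B made by Friedel–Crafts acylation of an arylacetoacetate, then formylation and triflate-to-bromide exchange.
4. Nucleophile: the mixed aryl methyl acetal of 3-methyl-2-oxobutanal carrying the whole phenanthrene unit (biaryl by ortho-metalation/Suzuki coupling, middle ring by directed remote metalation).
5. Ring order: ring B of the naphthalene; middle ring of the phenanthrene; ring C (key step); dioxane ring.

Key step: step 20

Remark on numbering: locants C1–C10a are those of the 3,4-dihydrophenanthren-2(1H)-one unit of the target, primed locants those of the phenanthrene unit; in this numbering the target is (3S,4S), with the C3 methoxy group and the C4 hydrogen cis.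
The enantiomer of the ammonium catalyst that gives the (S)-ketal carbon is used in step 20.

**Route**

Step 1
Reactants: 1 2-(3-methoxy-4-methylphenyl)acetic acid; 2 potassium 3-ethoxy-3-oxopropanoate
Product: 4 ethyl 4-(3-methoxy-4-methylphenyl)-3-oxobutanoate, via acyl imidazole 3 (not isolated)
Conditions: CDI, THF, 23 °C; then 2, MgCl2, Et3N, MeCN, 23 → 50 °C; aq. HCl
Reagents that add atoms: none
Why: Decarboxylative Claisen-type acylation of the magnesium malonate half-ester by the acyl imidazole is a standard β-keto ester synthesis and should tolerate the aryl ether.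

Step 2
Reactants: 4 ethyl 4-(3-methoxy-4-methylphenyl)-3-oxobutanoate
Product: 5 6-methoxy-7-methylnaphthalene-1,3-diol
Conditions: conc. H2SO4, 0 → 23 °C
Reagents that add atoms: none
Why: Intramolecular Friedel–Crafts acylation by the ester carbonyl para to the methoxy group, followed by enolisation, should close ring B as the naphthalene-1,3-diol.

Step 3
Reactants: 5 6-methoxy-7-methylnaphthalene-1,3-diol
Product: 6 2,4-dihydroxy-7-methoxy-6-methylnaphthalene-1-carbaldehyde
Conditions: POCl3, DMF, MeCN, 0 → 23 °C; then H2O, NaOAc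
Reagents that add atoms: N,N-dimethylformamide (CN(C)C=O); water (O)
Why: Vilsmeier–Haack formylation should go to C4 of the diol, the α-position that is ortho to one hydroxyl and para to the other.

Step 4
Reactants: 6 2,4-dihydroxy-7-methoxy-6-methylnaphthalene-1-carbaldehyde
Product: 7 4-(benzyloxy)-2-hydroxy-7-methoxy-6-methylnaphthalene-1-carbaldehyde
Conditions: BnBr (1.05 equiv), KHCO3, DMF, 40 °C
Reagents that add atoms: benzyl bromide (BrCc1ccccc1)
Why: Williamson etherification should take the more acidic para-hydroxyl, because the ortho-hydroxyl is held in a hydrogen bond to the aldehyde.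

Step 5
Reactants: 7 4-(benzyloxy)-2-hydroxy-7-methoxy-6-methylnaphthalene-1-carbaldehyde
Product: 8 4-(benzyloxy)-1-formyl-7-methoxy-6-methylnaphthalen-2-yl trifluoromethanesulfonate
Conditions: Tf2O, pyridine, CH2Cl2, 0 °C
Reagents that add atoms: trifluoromethanesulfonic anhydride (O=S(=O)(OS(=O)(=O)C(F)(F)F)C(F)(F)F)
Why: O-Sulfonylation of the remaining phenol turns the oxygen on the future C10a into a leaving group.

Step 6
Reactants: 8 4-(benzyloxy)-1-formyl-7-methoxy-6-methylnaphthalen-2-yl trifluoromethanesulfonate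
Product: 9 4-(benzyloxy)-2-bromo-7-methoxy-6-methylnaphthalene-1-carbaldehyde
Conditions: LiBr, [Cp*Ru(MeCN)3]OTf (5 mol%), 1,3-dimethyl-2-imidazolidinone, 100 °C
Reagents that add atoms: lithium bromide ([Li+].[Br-])
Why: Ruthenium-catalysed triflate-to-bromide exchange (nucleophilic substitution on the η6-arene complex) should give the aryl bromide, which, unlike the triflate, survives the hydroxide of step 20.

Step 7
Reactants: 9 4-(benzyloxy)-2-bromo-7-methoxy-6-methylnaphthalene-1-carbaldehyde
Product: 10 [4-(benzyloxy)-2-bromo-7-methoxy-6-methylnaphthalen-1-yl]methanol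
Conditions: NaBH4, MeOH–THF, 0 °C
Reagents that add atoms: none
Why: Borohydride reduction of the aryl aldehyde leaves the aryl bromide and the ethers untouched.

Step 8
Reactants: 10 [4-(benzyloxy)-2-bromo-7-methoxy-6-methylnaphthalen-1-yl]methanol
Product: 11 4-(benzyloxy)-2-bromo-1-(bromomethyl)-7-methoxy-6-methylnaphthalene
Conditions: PBr3, CH2Cl2, 0 °C; used crude
Reagents that add atoms: phosphorus tribromide (BrP(Br)Br)
Why: Bromination of the electron-rich benzylic alcohol should be fast at 0 °C, and the labile bromide is carried on without purification.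

Step 9
Reactants: 12 4-bromo-2,3-dimethylphenol
Product: 13 5-bromo-2-hydroxy-3,4-dimethylbenzaldehyde
Conditions: MgCl2, Et3N, (CH2O)n, MeCN, reflux
Reagents that add atoms: paraformaldehyde, as formaldehyde (C=O)
Why: Magnesium-mediated ortho-formylation (Casnati–Skattebøl) can only occupy the single free ortho position of the phenol.

Step 10
Reactants: 13 5-bromo-2-hydroxy-3,4-dimethylbenzaldehyde
Product: 14 5-bromo-2-(methoxymethoxy)-3,4-dimethylbenzaldehyde
Conditions: MOMCl, i-Pr2NEt, CH2Cl2, 0 → 40 °C
Reagents that add atoms: chloromethyl methyl ether (COCCl)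
Why: Acetal protection of the future O2' gives a group that survives organolithium bases and is later removed without touching benzyl ethers.

Step 11
Reactants: 14 5-bromo-2-(methoxymethoxy)-3,4-dimethylbenzaldehyde
Product: 16 5-bromo-2-(methoxymethoxy)-3,4-dimethylphenol, via aryl formate 15 (not isolated)
Conditions: mCPBA, NaHCO3, CH2Cl2, 23 °C; then K2CO3 (cat.), MeOH
Reagents that add atoms: 3-chloroperbenzoic acid (OOC(=O)c1cccc(Cl)c1)
Why: Baeyer–Villiger oxidation of the electron-rich ortho-alkoxy benzaldehyde with aryl migration, then methanolysis of the formate, should install the future O3'.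

Step 12
Reactants: 16 5-bromo-2-(methoxymethoxy)-3,4-dimethylphenol
Product: 17 1-(benzyloxy)-5-bromo-2-(methoxymethoxy)-3,4-dimethylbenzene
Conditions: BnBr, K2CO3, DMF, 23 °C
Reagents that add atoms: benzyl bromide (BrCc1ccccc1)
Why: Williamson benzylation differentiates the two catechol oxygens (O3' benzyl, O2' methoxymethyl).

Step 13
Reactants: 18 methyl 4-hydroxy-3-methylbenzoate
Product: 19 methyl 4-(benzyloxy)-3-methylbenzoate
Conditions: BnBr, K2CO3, acetone, reflux
Reagents that add atoms: benzyl bromide (BrCc1ccccc1)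
Why: Williamson benzylation protects the future 6'-hydroxyl as an ether that is stable to organolithium bases.

Step 14
Reactants: 19 methyl 4-(benzyloxy)-3-methylbenzoate
Product: 20 4-(benzyloxy)-N,N-diethyl-3-methylbenzamide
Conditions: Et2NH, AlMe3, toluene, 0 → 80 °C
Reagents that add atoms: diethylamine (CCNCC)
Why: Aluminium amide aminolysis of the ester gives the tertiary amide that serves as metalation director and later as the acylating carbon for C9'.

Step 15
Reactants: 20 4-(benzyloxy)-N,N-diethyl-3-methylbenzamide; 17 1-(benzyloxy)-5-bromo-2-(methoxymethoxy)-3,4-dimethylbenzene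
Product: 22 4-(benzyloxy)-2-[5-(benzyloxy)-4-(methoxymethoxy)-2,3-dimethylphenyl]-N,N-diethyl-5-methylbenzamide, via arylboronate 21 (not isolated)
Conditions: s-BuLi, TMEDA, THF, −78 °C; B(OMe)3, −78 → 23 °C; then 17, Pd(OAc)2 (3 mol%), SPhos (6 mol%), aq. K3PO4, 65 °C
Reagents that add atoms: none
Why: Amide-directed ortho-metalation at the less hindered ortho position, borylation and Suzuki–Miyaura coupling in one pot should give the biaryl with one ortho substituent on each ring.

Step 16
Reactants: 22 4-(benzyloxy)-2-[5-(benzyloxy)-4-(methoxymethoxy)-2,3-dimethylphenyl]-N,N-diethyl-5-methylbenzamide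
Product: 24 3,6-bis(benzyloxy)-9-methoxy-2-(methoxymethoxy)-1,7-dimethylphenanthrene, via lithium phenanthrenolate 23 (not isolated)
Conditions: LDA (3 equiv), THF, 0 → 23 °C; then Me2SO4, DMPU, 23 °C
Reagents that add atoms: dimethyl sulfate (COS(=O)(=O)OC)
Why: Directed remote metalation should lithiate the methyl group ortho to the biaryl axis (held close to the amide), which acylates itself on the amide to close the middle ring, and the air-sensitive 9-phenanthrenolate is O-methylated in the same flask.

Step 17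
Reactants: 24 3,6-bis(benzyloxy)-9-methoxy-2-(methoxymethoxy)-1,7-dimethylphenanthrene
Product: 25 3,6-bis(benzyloxy)-9-methoxy-1,7-dimethylphenanthren-2-ol
Conditions: HCl (3 M aq.), MeOH–THF, 50 °C
Reagents that add atoms: none
Why: Acidic acetal exchange removes the methoxymethyl group and leaves benzyl and methyl aryl ethers intact.

Step 18
Reactants: 26 methyl 2,2-dimethoxyacetate
Product: 28 1,1-dimethoxy-3-methylbutan-2-one, via Weinreb amide 27 (not isolated)
Conditions: MeNH(OMe)·HCl, i-PrMgCl (4.5 equiv), THF, −20 → 23 °C; aq. NH4Cl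
Reagents that add atoms: isopropylmagnesium chloride (CC(C)[Mg]Cl)
Why: In situ Weinreb amide formation and Grignard addition (Weinreb ketone synthesis) should stop at the ketone through the chelated tetrahedral intermediate.

Step 19
Reactants: 28 1,1-dimethoxy-3-methylbutan-2-one; 25 3,6-bis(benzyloxy)-9-methoxy-1,7-dimethylphenanthren-2-ol
Product: 30 1-{[3,6-bis(benzyloxy)-9-methoxy-1,7-dimethylphenanthren-2-yl]oxy}-1-methoxy-3-methylbutan-2-one (racemic at the acetal carbon), via chloro ether 29 (not isolated)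
Conditions: 28, AcCl, I2 (cat.), 50 °C, then evaporation; 25, NaH, THF–DMF, 0 °C; crude 29, 0 → 23 °C
Reagents that add atoms: none
Why: Acetal-to-α-chloro ether exchange with acetyl chloride, then O-alkylation of the phenoxide by the doubly activated α-chloro-α-methoxy ketone, should give the mixed acetal; C-alkylation is excluded because both ortho positions are substituted.

Step 20
Reactants: 30 1-{[3,6-bis(benzyloxy)-9-methoxy-1,7-dimethylphenanthren-2-yl]oxy}-1-methoxy-3-methylbutan-2-one; 11 4-(benzyloxy)-2-bromo-1-(bromomethyl)-7-methoxy-6-methylnaphthalene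
Product: 32 (3S)-9-(benzyloxy)-3-{[3,6-bis(benzyloxy)-9-methoxy-1,7-dimethylphenanthren-2-yl]oxy}-3,6-dimethoxy-1,1,7-trimethyl-3,4-dihydrophenanthren-2(1H)-one, via benzylated ketone 31 (not isolated)
Conditions: CsOH·H2O (5 equiv), homochiral 3,3'-bis(3,4,5-trifluorophenyl)binaphthyl-derived N-spiro quaternary ammonium bromide (3 mol%, enantiomer giving 31), toluene, −20 °C; then, same flask, Pd2(dba)3 (2.5 mol%), t-Bu3P·HBF4 (10 mol%), NaOt-Bu (3 equiv), 80 °C
Reagents that add atoms: none
Why: Proposed new method: the α,α-dioxygenated methine C3–H of 30 is the more acidic α-position (inductive effect of the methoxy and aryloxy groups), so interfacial hydroxide should give the C3 enolate as a tight ion pair with the C2-symmetric ammonium cation, and SN2 attack on the benzylic bromide of 11 from the unshielded face forms C3–C4 irreversibly and sets the (S)-ketal carbon (closest known type: asymmetric phase-transfer benzylation of prochiral enolates to quaternary α-carbons). The aryl bromide is inert in this stage; after zerovalent palladium and NaOt-Bu are added, the only enolisable position left, the isopropyl C1–H, is arylated intramolecularly by oxidative addition at C10a–Br, enolate binding and C–C reductive elimination (closest known type: intramolecular ketone α-arylation to quaternary benzylic carbons). Ring C is closed in this second event in the 6-(enolendo) mode through a seven-membered palladacycle, and no other ring size is open because C3 is already quaternary. The one new stereocenter, C3, is under catalyst control, with the large aryloxy and the small methoxy group fixing the enolate geometry; C1 is not stereogenic. The step needs site selectivity (C3 over C1 in the alkylation, secured by the acidity difference), C- over O-alkylation (soft benzylic bromide in toluene) and chemoselectivity between the two C–Br bonds (benzylic bromide by SN2 at −20 °C, aryl bromide only by palladium at 80 °C).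

Step 21
Reactants: 32 (3S)-9-(benzyloxy)-3-{[3,6-bis(benzyloxy)-9-methoxy-1,7-dimethylphenanthren-2-yl]oxy}-3,6-dimethoxy-1,1,7-trimethyl-3,4-dihydrophenanthren-2(1H)-one
Product: 33 (3S)-9-hydroxy-3-[(3,6-dihydroxy-9-methoxy-1,7-dimethylphenanthren-2-yl)oxy]-3,6-dimethoxy-1,1,7-trimethyl-3,4-dihydrophenanthren-2(1H)-one
Conditions: H2 (1 atm), Pd/C (10%), EtOAc–EtOH, 23 °C
Reagents that add atoms: none
Why: Hydrogenolysis should remove the three O-benzyl groups; at this stage there is no benzylic C–O bond in the skeleton, the C2 ketone lies between two quaternary carbons, and the C3 ketal is not affected.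

Step 22
Reactants: 33 (3S)-9-hydroxy-3-[(3,6-dihydroxy-9-methoxy-1,7-dimethylphenanthren-2-yl)oxy]-3,6-dimethoxy-1,1,7-trimethyl-3,4-dihydrophenanthren-2(1H)-one
Product: 35 actephilol C, via para-quinone methide 34 (not isolated)
Conditions: Ag2O (1.2 equiv), CH2Cl2 (0.005 M), 0 → 23 °C, dark
Reagents that add atoms: none
Why: Oxidation of the 4-alkyl-1-naphthol (C9–OH para to C4a–C4H2) to the para-quinone methide and intramolecular oxa-1,6-addition of the 3'-hydroxyl, as in oxidative benzodioxane neolignan syntheses, should close the dioxane; the short ortho-phenylene tether on C3 can deliver oxygen to C4 only on the face of the C3–O2' bond, so the (3S)-center sets (4S) and the cis ring fusion.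

**Compound list**

1 | 2-(3-methoxy-4-methylphenyl)acetic acid | OC(=O)Cc1ccc(C)c(OC)c1 | starting material
2 | potassium 3-ethoxy-3-oxopropanoate (potassium ethyl malonate) | CCOC(=O)CC(=O)[O-].[K+] | starting material
3 | 1-[2-(3-methoxy-4-methylphenyl)acetyl]imidazole (not isolated) | O=C(Cc1ccc(C)c(OC)c1)n1ccnc1 | intermediate
4 | ethyl 4-(3-methoxy-4-methylphenyl)-3-oxobutanoate | CCOC(=O)CC(=O)Cc1ccc(C)c(OC)c1 | intermediate
5 | 6-methoxy-7-methylnaphthalene-1,3-diol | COc1cc2cc(O)cc(O)c2cc1C | intermediate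
6 | 2,4-dihydroxy-7-methoxy-6-methylnaphthalene-1-carbaldehyde | O=Cc1c(O)cc(O)c2cc(C)c(OC)cc12 | intermediate
7 | 4-(benzyloxy)-2-hydroxy-7-methoxy-6-methylnaphthalene-1-carbaldehyde | O=Cc1c(O)cc(OCc3ccccc3)c2cc(C)c(OC)cc12 | intermediate
8 | 4-(benzyloxy)-1-formyl-7-methoxy-6-methylnaphthalen-2-yl trifluoromethanesulfonate | O=Cc1c(OS(=O)(=O)C(F)(F)F)cc(OCc3ccccc3)c2cc(C)c(OC)cc12 | intermediate
9 | 4-(benzyloxy)-2-bromo-7-methoxy-6-methylnaphthalene-1-carbaldehyde | O=Cc1c(Br)cc(OCc3ccccc3)c2cc(C)c(OC)cc12 | intermediate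
10 | [4-(benzyloxy)-2-bromo-7-methoxy-6-methylnaphthalen-1-yl]methanol | OCc1c(Br)cc(OCc3ccccc3)c2cc(C)c(OC)cc12 | intermediate
11 | 4-(benzyloxy)-2-bromo-1-(bromomethyl)-7-methoxy-6-methylnaphthalene | BrCc1c(Br)cc(OCc3ccccc3)c2cc(C)c(OC)cc12 | intermediate
12 | 4-bromo-2,3-dimethylphenol | Cc1c(O)ccc(Br)c1C | starting material
13 | 5-bromo-2-hydroxy-3,4-dimethylbenzaldehyde | Cc1c(O)c(C=O)cc(Br)c1C | intermediate
14 | 5-bromo-2-(methoxymethoxy)-3,4-dimethylbenzaldehyde | Cc1c(OCOC)c(C=O)cc(Br)c1C | intermediate
15 | 5-bromo-2-(methoxymethoxy)-3,4-dimethylphenyl formate (not isolated) | Cc1c(OCOC)c(OC=O)cc(Br)c1C | intermediate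
16 | 5-bromo-2-(methoxymethoxy)-3,4-dimethylphenol | Cc1c(OCOC)c(O)cc(Br)c1C | intermediate
17 | 1-(benzyloxy)-5-bromo-2-(methoxymethoxy)-3,4-dimethylbenzene | Cc1c(OCOC)c(OCc2ccccc2)cc(Br)c1C | intermediate
18 | methyl 4-hydroxy-3-methylbenzoate | COC(=O)c1ccc(O)c(C)c1 | starting material
19 | methyl 4-(benzyloxy)-3-methylbenzoate | COC(=O)c1ccc(OCc2ccccc2)c(C)c1 | intermediate
20 | 4-(benzyloxy)-N,N-diethyl-3-methylbenzamide | CCN(CC)C(=O)c1ccc(OCc2ccccc2)c(C)c1 | intermediate
21 | dimethyl [5-(benzyloxy)-2-(diethylcarbamoyl)-4-methylphenyl]boronate (not isolated) | CCN(CC)C(=O)c1cc(C)c(OCc2ccccc2)cc1B(OC)OC | intermediate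
22 | 4-(benzyloxy)-2-[5-(benzyloxy)-4-(methoxymethoxy)-2,3-dimethylphenyl]-N,N-diethyl-5-methylbenzamide | CCN(CC)C(=O)c1cc(C)c(OCc2ccccc2)cc1-c1cc(OCc2ccccc2)c(OCOC)c(C)c1C | intermediate
23 | lithium 3,6-bis(benzyloxy)-2-(methoxymethoxy)-1,7-dimethylphenanthren-9-olate (not isolated) | [Li+].[O-]c1cc2c(C)c(OCOC)c(OCc3ccccc3)cc2c2cc(OCc3ccccc3)c(C)cc12 | intermediate
24 | 3,6-bis(benzyloxy)-9-methoxy-2-(methoxymethoxy)-1,7-dimethylphenanthrene | COc1cc2c(C)c(OCOC)c(OCc3ccccc3)cc2c2cc(OCc3ccccc3)c(C)cc12 | intermediate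
25 | 3,6-bis(benzyloxy)-9-methoxy-1,7-dimethylphenanthren-2-ol | COc1cc2c(C)c(O)c(OCc3ccccc3)cc2c2cc(OCc3ccccc3)c(C)cc12 | intermediate
26 | methyl 2,2-dimethoxyacetate | COC(OC)C(=O)OC | starting material
27 | N,2,2-trimethoxy-N-methylacetamide (not isolated) | COC(OC)C(=O)N(C)OC | intermediate
28 | 1,1-dimethoxy-3-methylbutan-2-one | COC(OC)C(=O)C(C)C | intermediate
29 | 1-chloro-1-methoxy-3-methylbutan-2-one (not isolated, racemic) | COC(Cl)C(=O)C(C)C | intermediate
30 | 1-{[3,6-bis(benzyloxy)-9-methoxy-1,7-dimethylphenanthren-2-yl]oxy}-1-methoxy-3-methylbutan-2-one (racemic at the acetal carbon, which is erased on enolisation) | COc1cc2c(C)c(OC(OC)C(=O)C(C)C)c(OCc3ccccc3)cc2c2cc(OCc3ccccc3)c(C)cc12 | intermediate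
31 | (2S)-2-{[3,6-bis(benzyloxy)-9-methoxy-1,7-dimethylphenanthren-2-yl]oxy}-1-[4-(benzyloxy)-2-bromo-7-methoxy-6-methylnaphthalen-1-yl]-2-methoxy-4-methylpentan-3-one (not isolated) | CC(C)C(=O)[C@@](OC)(Oc1c(C)c2cc(OC)c3cc(C)c(OCc4ccccc4)cc3c2cc1OCc1ccccc1)Cc1c(Br)cc(OCc2ccccc2)c2cc(C)c(OC)cc12 | intermediate
32 | (3S)-9-(benzyloxy)-3-{[3,6-bis(benzyloxy)-9-methoxy-1,7-dimethylphenanthren-2-yl]oxy}-3,6-dimethoxy-1,1,7-trimethyl-3,4-dihydrophenanthren-2(1H)-one | COc1cc2c3c(cc(OCc4ccccc4)c2cc1C)C(C)(C)C(=O)[C@@](OC)(Oc1c(C)c2cc(OC)c4cc(C)c(OCc5ccccc5)cc4c2cc1OCc1ccccc1)C3 | intermediate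
33 | (3S)-9-hydroxy-3-[(3,6-dihydroxy-9-methoxy-1,7-dimethylphenanthren-2-yl)oxy]-3,6-dimethoxy-1,1,7-trimethyl-3,4-dihydrophenanthren-2(1H)-one | COc1cc2c3c(cc(O)c2cc1C)C(C)(C)C(=O)[C@@](OC)(Oc1c(C)c2cc(OC)c4cc(C)c(O)cc4c2cc1O)C3 | intermediate
34 | (3S)-3-[(3,6-dihydroxy-9-methoxy-1,7-dimethylphenanthren-2-yl)oxy]-3,6-dimethoxy-1,1,7-trimethylphenanthrene-2,9(1H,3H)-dione, the para-quinone methide with C4=C4a and C10=C10a double bonds (not isolated) | COc1cc2c(cc1C)C(=O)C=C1C2=C[C@](OC)(Oc2c(C)c3cc(OC)c4cc(C)c(O)cc4c3cc2O)C(=O)C1(C)C | intermediate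
35 | actephilol C, (3S,4S), cis-fused benzodioxane ketal | COc1cc2c3c(cc(O)c2cc1C)C(C)(C)C(=O)[C@@]1(OC)Oc2c(cc4c(cc(OC)c5cc(C)c(O)cc54)c2C)O[C@@H]31 | target

**Step count and risks**

Total steps: 22. Longest linear sequence: 11 steps (12 to 35 through steps 9–12, 15–17 and 19–22; the branch from 1 through steps 1–8 and 20–22 is equally long).

Steps most likely to fail:

1. Step 20 (Proposed new method). The enantioface discrimination in the ammonium enolate ion pair may be insufficient, alkylation may take place at the isopropyl carbon or at the enolate oxygen, or hydroxide may consume the benzylic bromide before C–C bond formation. The fallback uses known chemistry and sets out from 30 and 11. Benzylation under achiral phase-transfer conditions (Bu4NBr, 50% aq. KOH, toluene, 0 °C) should give the racemic benzylated ketone F1, which is isolated and cyclised by intramolecular α-arylation (Pd2(dba)3, t-Bu3P·HBF4, NaOt-Bu, toluene, 80 °C) to the racemic annulation product F2. The enantiomers of F2 are separated by preparative HPLC on an amylose tris(3,5-dimethylphenylcarbamate) stationary phase, and the (3S)-enantiomer is 32, where the route is rejoined.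

2. Step 22. One-electron oxidation of the two phenols of the phenanthrene unit may compete with quinone methide formation, and the product, which still carries a C4–H para to the free naphthol, may be oxidised further. The fallback sets out from 32 and moves the oxidation ahead of the deprotection. Benzylic oxidation of the electron-rich C4 methylene (DDQ, CH2Cl2–H2O, 0 °C) should give the (3R)-9-(benzyloxy)-3-aryloxy-3,6-dimethoxy-1,1,7-trimethylphenanthrene-2,4(1H,3H)-dione F3 (same spatial arrangement at C3; the descriptor changes with the priorities). Reduction of the aryl ketone (NaBH4, CeCl3·7H2O, MeOH, −20 °C) should give the C4 alcohol F4 as a mixture of C4 epimers, which does not matter. Hydrogenolysis (H2, Pd/C, EtOAc) should give the tetraol F5, and a catalytic acid (pyridinium 4-toluenesulfonate, CH2Cl2, 23 °C) ionises the para-hydroxybenzylic alcohol to the same para-quinone methide 34, which closes to 35.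

3. Step 19. The α-chloro ether may be lost by hydrolysis or elimination before the hindered, doubly ortho-substituted phenoxide is alkylated. The fallback sets out from 25. O-Alkylation with the isolable reagent methyl 2-bromo-2-methoxyacetate (K2CO3, DMF, 23 °C) should give methyl 2-{[3,6-bis(benzyloxy)-9-methoxy-1,7-dimethylphenanthren-2-yl]oxy}-2-methoxyacetate F6. A one-pot Weinreb ketone synthesis (MeNH(OMe)·HCl, i-PrMgCl, THF, −20 → 23 °C) then converts the ester into the isopropyl ketone 30, where the route is rejoined.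

**Further compounds**

F1 | step 20 | racemic 2-{[3,6-bis(benzyloxy)-9-methoxy-1,7-dimethylphenanthren-2-yl]oxy}-1-[4-(benzyloxy)-2-bromo-7-methoxy-6-methylnaphthalen-1-yl]-2-methoxy-4-methylpentan-3-one | CC(C)C(=O)C(OC)(Oc1c(C)c2cc(OC)c3cc(C)c(OCc4ccccc4)cc3c2cc1OCc1ccccc1)Cc1c(Br)cc(OCc2ccccc2)c2cc(C)c(OC)cc12
F2 | step 20 | racemic 9-(benzyloxy)-3-{[3,6-bis(benzyloxy)-9-methoxy-1,7-dimethylphenanthren-2-yl]oxy}-3,6-dimethoxy-1,1,7-trimethyl-3,4-dihydrophenanthren-2(1H)-one | COc1cc2c3c(cc(OCc4ccccc4)c2cc1C)C(C)(C)C(=O)C(OC)(Oc1c(C)c2cc(OC)c4cc(C)c(OCc5ccccc5)cc4c2cc1OCc1ccccc1)C3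
F3 | step 22 | (3R)-9-(benzyloxy)-3-{[3,6-bis(benzyloxy)-9-methoxy-1,7-dimethylphenanthren-2-yl]oxy}-3,6-dimethoxy-1,1,7-trimethylphenanthrene-2,4(1H,3H)-dione | COc1cc2c3c(cc(OCc4ccccc4)c2cc1C)C(C)(C)C(=O)[C@@](OC)(Oc1c(C)c2cc(OC)c4cc(C)c(OCc5ccccc5)cc4c2cc1OCc1ccccc1)C3=O
F4 | step 22 | (3S)-9-(benzyloxy)-3-{[3,6-bis(benzyloxy)-9-methoxy-1,7-dimethylphenanthren-2-yl]oxy}-4-hydroxy-3,6-dimethoxy-1,1,7-trimethyl-3,4-dihydrophenanthren-2(1H)-one (mixture of C4 epimers) | COc1cc2c3c(cc(OCc4ccccc4)c2cc1C)C(C)(C)C(=O)[C@@](OC)(Oc1c(C)c2cc(OC)c4cc(C)c(OCc5ccccc5)cc4c2cc1OCc1ccccc1)C3O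
F5 | step 22 | (3S)-4,9-dihydroxy-3-[(3,6-dihydroxy-9-methoxy-1,7-dimethylphenanthren-2-yl)oxy]-3,6-dimethoxy-1,1,7-trimethyl-3,4-dihydrophenanthren-2(1H)-one (mixture of C4 epimers) | COc1cc2c3c(cc(O)c2cc1C)C(C)(C)C(=O)[C@@](OC)(Oc1c(C)c2cc(OC)c4cc(C)c(O)cc4c2cc1O)C3O
F6 | step 19 | methyl 2-{[3,6-bis(benzyloxy)-9-methoxy-1,7-dimethylphenanthren-2-yl]oxy}-2-methoxyacetate (racemic) | COC(=O)C(OC)Oc1c(C)c2cc(OC)c3cc(C)c(OCc4ccccc4)cc3c2cc1OCc1ccccc1
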